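1. The ratio of coupling partner to substrate on Sunday's run is 11.0, and the substrate there falls by about the same factor in equal times, so I read that run as pseudo-first-order, with a constant of 0.139 h⁻¹ from its first and last readings.

| flask | substrate | coupling partner | initiator | remark | time |
|---|---|---|---|---|---|
| Sunday's | 2 mM | 22 mM | 0.60 mM | run made earlier |  |
| south | 2.0 mM | 22.0 mM | 0.40 mM |  | 20 h |
| south-west | 6.0 mM | 22.0 mM | 0.40 mM |  | 20 h |
| north | 20 mM | 22.0 mM | 0.40 mM |  | 20 h |
| north-east | 60 mM | 22.0 mM | 0.40 mM |  | 20 h |

Sunday's run (percent of the substrate charged)

| time / h | target / % | substrate / % |
|---|---|---|
| 1.50 | 20.3 | 80.4 |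
| 4.00 | 42.0 | 56.9 |
| 8.00 | 65.9 | 31.4 |
| 12.0 | 78.4 | 18.7 |

(each reading ± 1 percentage point)

- percent here means substrate units held: one ended chains B or side product counts as two
- candidate steps: coupling partner + first chain carrier <-> target + second chain carrier; substrate + target -> side product; 2 second chain carrier -> ended chains A; initiator -> 2 initiating radical; 2 first chain carrier -> ended chains B; substrate + initiating radical -> capped initiator + first chain carrier; substrate + second chain carrier -> by-product + first chain carrier
- "hardly changes" means that all values lie within two and a half points (for a concentration: within two and a half percent of the largest)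
- no earlier run changes the charge of initiator; that part of a forecast is a guess

- [target] at the end for south, south-west, north, north-east, in this order
- the shape of the row from first to last (falls, then rises / rises, then falls / rises all the way / falls all the way / hardly changes)

2. I take the second chain carrier as steady: the initiator feeds in carriers as fast as pairs of second chain carrier end. Its level then goes with the square root of the initiator, and the substrate charge does not enter it.

3. Initiator: going from 0.60 mM to 0.40 mM should scale the constant by that root. This gives the chain constant, the share of substrate used per hour at this initiator charge, 0.113 h⁻¹. This step is a guess, since no earlier run changes the initiator.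

4. Time: over 20 h the chain constant leaves 10.3 % of the substrate.

5. Substrate charge: the same share should remain at each charge, so the amount converted grows with the charge, from 1.79 mM in south to 53.8 mM in north-east. That north-east figure is more than the 22.0 mM of coupling partner, and each forward turn spends one coupling partner for one target, so the share reckoned from the chain constant overshoots what the charge allows in north-east. Coupling partner is therefore the limiting reagent in north-east, and by my reckoning it is used up at about 4.03 h.

6. Side step: Sunday's balance gap reads 2.9 percentage points at 12.0 h. This loss goes with substrate times target, so its share grows with the charge. In north-east the remaining substrate then stands with the target for the rest of the run. I commit to a row that rises, then falls.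

7. The forecast, which takes 0.117 per hour where I take 0.113 h⁻¹, gives 1.76 mM, 5 mM, 13 mM and 6 mM, shape rises, then falls, and says: “The leftover substrate (about 30 mM) then eats target for 15 h”

8. The flask gives 1.75 mM, 4.95 mM, 14.1 mM and 8.06 mM, shape rises, then falls.

    coupling partner + first chain carrier ⇌ target + second chain carrier (K = 1.30, k = 18000 M⁻¹ s⁻¹)
    substrate + target → side product (k = 1.90 M⁻¹ h⁻¹)
    2 second chain carrier → ended chains A (k = 1.00 × 10⁹ M⁻¹ s⁻¹)
    initiator → 2 initiating radical (k = 0.00470 h⁻¹)
    2 first chain carrier → ended chains B (k = 3.00 × 10⁶ M⁻¹ s⁻¹)
    substrate + initiating radical → capped initiator + first chain carrier (k = 1.30 × 10⁶ M⁻¹ s⁻¹)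
    substrate + second chain carrier → by-product + first chain carrier (k = 42000 M⁻¹ s⁻¹)

9. North-east ends with coupling partner at 0 % of its charge, target at 13.4 % and side product at 46.5 % of the substrate charged. The chain constant of 0.113 h⁻¹ gave 10.3 % of the substrate left at the end. South stands at 9.87 %, and north, charged ten times as much substrate, at 8.10 %.

The readings stem from a simulated flask with made-up constants, and the scatter is random.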